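# Proposed total synthesis of CNP0320711.1 (7,12-dioxo-6,7-seco-ent-kaur-16-ene-6,19-dioic acid)

## Structural features

The target is a 6,7-seco-ent-kaurane: ring A (C1–C5, C10) is joined through the single bond C9–C10 to a bicyclo[3.2.1]octane made of ring C (C8, C9, C11, C12, C13, C14) and ring D (C8, C14, C13, C16, C15). Ring A carries three contiguous stereocentres: quaternary C4 (methyl C18, axial carboxyl C19), C5 (carboxyl C6) and quaternary C10 (methyl C20). C10 is bonded to C9, which sits next to the quaternary bridgehead C8 (formyl C7); C13 is the second bridgehead. The fragile groups are the non-enolisable C7 aldehyde, the C12 ketone, the exocyclic C16=C17 alkene (sensitive to acid and to ozone), and the cis-vicinal C6/C19 diacid, whose axial C19 carboxyl is hard to unmask from an ordinary ester late in a route. The real difficulty is the congested C4–C5–C10–C9–C8 array, five adjacent stereocentres of which three are quaternary, spanning the junction between ring A and the bicycle. A second problem is that C6 and C7 stand at different oxidation levels. The key step exploits the fact that C6 on C5 and C7 on C8 are the two ends of a cleaved C6=C7 double bond. Rejoining them gives a cyclohexene ring B (C5, C6, C7, C8, C9, C10) fused trans to ring A, an octalin that a [4+2] addition between a C5–C8 diene and a C9=C10 dienophile can form. The cis relation of C19 and C6 on ring A also allows a five-membered lactol or anhydride, which the route uses both to tell C6 from C7 and to protect both acids.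

## Logic of the disconnections

**29 ⇐ 28 ⇐ 27 ⇐ 26.** No carbon–carbon bond is cut. The two acid C–OH bonds at C6 and C19 are joined as the cyclic anhydride 28, which goes back to the lactol 27 and its methyl pseudo-ester 26. The reason is that both acids can then be set free at the very end by water, and C6 stays one oxidation level away from C7 until then. The gain is one neutral, hindered lactone in place of two acids. The demand is a final oxidation that takes a lactol beside the C7 aldehyde, and an acid hydrolysis that leaves C16=C17 alone.

**26 ⇐ 24 (through 25).** The bonds C8–C15 (ring D) and C13–C14 (ring C) are cut. C13 is acidic (α to C12 and allylic) and C15 is allylic, so the bicycle unfolds to an acrolein unit on C8 and a 2-(acetoxymethyl)allyl ketone on the same chain. Both rings, the quaternary C8 and C13 disappear. The forward step must make C13, not C11, add to C14, and must bring C15 to the face of C8 anti to C10.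

**24 ⇐ 23 ⇐ 22.** The C8=C14 bond is cut (C14 is a one-carbon unit) and the C7 aldehyde is returned to its dimethyl acetal. The reactive acrolein is thus made last, and C7 is masked while an organolithium is used. The forward steps must methylenate only the aldehyde and must hydrolyse the acetal without opening the pseudo-ester.

**22 ⇐ 19 + 20.** The bond C12–C13 is cut. C13, C16, C17 and C15 with the C15 oxygen come from one commercial four-carbon unit, 20. The forward step needs a single addition to the amide carbonyl of 19 in the presence of a lactone.

**19 ⇐ 17 (through 18).** C6 and C7 are rejoined as the C6=C7 alkene, which restores ring B. An acetal and a pseudo-ester collapse to an alkene and a free acid. The forward cleavage must give two differentiated termini; the cis C19 acid does this by capturing only the C6 aldehyde.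

**17 ⇐ 16 ⇐ 14 ⇐ 12 ⇐ 11.** C11 is excised: the bonds C9–C11 and C11–C12 are replaced by C9–C12, and the carboxyl groups return to methyl esters. The cycloadduct carries C12 directly on C9, so one carbon must be inserted afterwards. The forward steps must tell the equatorial ester on C9 from the axial C19 ester and must move C9 with retention.

**11 ⇐ 10.** The bonds C5–C10 and C8–C9 are cut (key step). Rings A and B and the stereocentres C5, C9 and C10 disappear together, leaving an acyclic triene with one stereocentre. The forward step needs endo selectivity, an E dienophile, an E diene and face control by C4.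

**10 ⇐ 7 + 8.** The C5=C6 bond is cut, leaving a C4 aldehyde and a three-carbon ylide. The forward step must end with the E diene.

**7 ⇐ 6 ⇐ 5 ⇐ 4.** The oxidation level of C5 is adjusted, and the C4 stereocentre is traced to the prochiral malonate 4, whose two ester groups are enantiotopic. The forward step needs one enantiotopic ester hydrolysed and then the acid, not an ester, reduced.

**4 ⇐ 2 + 3.** The bond C3–C4 is cut (malonate alkylation). The electrophile 2 already holds the E enoate, so no ketone has to be carried through basic alkylation or through the borane step.

**2 ⇐ 1.** The bonds C10–C20 and C9–C12 are cut. Both are made by one syn carbometalation–acylation of a terminal alkyne, which fixes the 2E geometry without an olefination that would give E/Z mixtures.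

## Other disconnections considered

**Alternative 1:** The cut is C13–C16 in ring D, traced to the achiral cyclohexa-2,5-dienone A1 (quaternary C8 with the C7 ester and a 2-oxo-3-silylpropyl arm, reachable from benzoic acid by Birch alkylation and oxidation). In the forward step, copper hydride from Cu(OAc)2, DTBM-SEGPHOS and tetramethyldisiloxane would deliver hydride to C14 of one enantiotopic enone arm, and the C13 copper enolate would add to the C16 ketone to give the β-hydroxysilane A2.
- In its favour: enantiocontrol comes from a catalyst acting on an achiral precursor. C8, C13 and C16 are set in one step. C13 is the only enolate that can form. The methylene is latent as a Peterson precursor, so it would survive oxidative steps.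
- Where it is better: for building the bicycle it is shorter and better controlled than steps 13–16 of the chosen plan.
- Against it here: the hardest part of the target is left open. The C9–C10 bond would have to join the β-carbon of the remaining enone to a quaternary carbon, and C4, C5 and C10 would have to be set relative to C9 across that bond. C7 would still have to go from ester to aldehyde beside a ketone. The tertiary β-hydroxysilane could undergo retro-aldol cleavage or early elimination under basic conditions.
- Comparison: on structure, the chosen plan puts its strongest step where the congestion is; the alternative puts it on the easier half. On mechanism, both use known reaction types, and catalyst control is in principle equal or better than the esterase step 3. On step economy, A2 is near in few steps, but adding ring A would probably take more steps than the eleven that follow step 7.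

**Alternative 2:** The cut is C5–C10 and C3–C4, with ring A made last. In the triene A3 a diene (C10, C1, C2, C3) hangs on C9 of a finished bicycle and a citraconate dienophile (C4=C5) is tied to C8 through C7, oxygen and C6. Heating would give the lactone-bridged cycloadduct A4.
- In its favour: C6 and C7 are differentiated from the start (acyl against alkoxy). The cis C19/C6 relation follows from the Z dienophile. The bicycle could be prepared separately.
- Where it is better: on the C6/C7 problem it is better than the chosen plan, which needs the lactol device of step 12.
- Against it here: the cycloaddition would have to form both quaternary carbons C4 and C10 at once, from a trisubstituted dienophile and a diene terminus that carries a methyl group on its inside position. The tether is an ester that prefers the wrong conformation and closes a seven-membered ring. The configuration of C10 relative to C9 would depend on rotamer control about the C9–C10 bond. Afterwards C1=C2 would need hydrogenation, C7 would need oxidation after lactone opening, and C16 would need methylenation beside a ketone and an aldehyde.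
- Comparison: on structure, the chosen plan sets C9 and C10 as neighbours in one transition state through alkene geometry, which is more secure. On mechanism, both are thermal or Lewis-acid [4+2] additions, but an all-carbon four-atom tether is the better precedented. On step economy, the two are comparable at best, because the bicycle must be made first and four redox or olefination steps follow.

**Alternative 3:** The cut is C12–C13, with ring C made last. In A5 a C12 acid chloride and a cyclopentenylmethylsilane sit on the same C9; TiCl4 would trigger attack through C13 with loss of silicon to give the methylene ketone thioester A6.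
- In its favour: C13 is the only nucleophilic carbon. The methylene would appear regiospecifically on C16 and the C12 ketone directly. The thioester is a mild aldehyde precursor.
- Where it is better: on regiochemical certainty of ring closure it is better than step 16 of the chosen plan, where C11 can compete.
- Against it here: A5 already contains every difficult centre (C4, C5, C10, C9, C8), so its own synthesis is not simplified. The quaternary C8 lies in a cyclopentene whose two arms differ only by the position of the alkene. TiCl4 would meet three Lewis-basic carbonyl groups. The end would need hydrolysis of two hindered methyl esters beside an aldehyde, harsher than the anhydride release of step 18.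
- Comparison: on mechanism, the cationic cyclisation is as well precedented as the Diels–Alder step. On structure, the difficulty is moved into the fragment rather than removed. On step economy, it is likely to be longer.

Key step: step 7

**Remarks on the chemistry (one line each)**

- Numbering: ent-kaurane numbers are used for all intermediates; the conjugated ester carbon of 10 and 11 becomes C12, and C11 is the carbon inserted in steps 9 and 10.
- Structure: counted from its conjugated ester carbon, 10 is an undeca-2,8,10-trienoate (a 1,7,9-decatriene counted from C9); a deca-2,7,9-trienoate would close a five-membered ring, not ring A.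
- Assumption: the esterase is taken to hydrolyse the pro-S ester of 4, giving (R)-5, the sense expected for 2-methylmalonates with a long second chain.
- Mixtures: the acetal carbon C6 in 18, 19, 21–27 and the centres C8 and C13 in 25 form as epimer mixtures that converge later; they are written without configuration.

## Route

Step 1
Reactants: 1 5-chloropent-1-yne
Product: 2 methyl (2E)-6-chloro-3-methylhex-2-enoate
Conditions: Me3Al (2.0 equiv), Cp2ZrCl2 (0.2 equiv), (CH2Cl)2, 0 °C to rt; then ClCO2Me (1.5 equiv), 0 °C to rt; aq. HCl
Reagents that add atoms: trimethylaluminium C[Al](C)C; methyl chloroformate COC(=O)Cl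
Why: Zirconium-catalysed syn carboalumination (Negishi) puts the methyl group C20 on C10 and aluminium on C9, and the alkenylalane is acylated by the chloroformate with retention, so the ester ends cis to the methyl group and the 2E dienophile geometry is fixed stereospecifically. The primary chloride is inert to both operations.

Step 2
Reactants: 2 methyl (2E)-6-chloro-3-methylhex-2-enoate; 3 dimethyl 2-methylpropanedioate
Product: 4 dimethyl 2-[(4E)-6-methoxy-4-methyl-6-oxohex-4-en-1-yl]-2-methylpropanedioate
Conditions: NaH (1.1 equiv), DMF, 0 °C; then 2, NaI (0.1 equiv), 70 °C
Reagents that add atoms: none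
Why: Malonic ester alkylation (SN2 through the iodide formed in situ) makes the C3–C4 bond; the stabilised malonate anion is too weak a base to deprotonate the enoate and too hindered to add to its β,β-disubstituted carbon. C4 is still prochiral.

Step 3
Reactants: 4 dimethyl 2-[(4E)-6-methoxy-4-methyl-6-oxohex-4-en-1-yl]-2-methylpropanedioate
Product: 5 (2R,6E)-8-methoxy-2-(methoxycarbonyl)-2,6-dimethyl-8-oxooct-6-enoic acid
Conditions: pig liver esterase, 0.1 M phosphate buffer pH 7.5/DMSO (9:1), 30 °C, pH-stat (1 M NaOH, 1.0 equiv); then HCl to pH 2
Reagents that add atoms: water O
Why: Enzymatic desymmetrisation of a prochiral 2,2-disubstituted malonate: the esterase hydrolyses one of the two enantiotopic methyl esters and so sets C4. The hindered conjugated ester is a much poorer substrate, and the reaction is stopped after one equivalent of base.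

Step 4
Reactants: 5 (2R,6E)-8-methoxy-2-(methoxycarbonyl)-2,6-dimethyl-8-oxooct-6-enoic acid
Product: 6 dimethyl (2E,7R)-7-(hydroxymethyl)-3,7-dimethyloct-2-enedioate
Conditions: BH3·SMe2 (1.3 equiv), THF, 0 °C to rt; MeOH
Reagents that add atoms: none
Why: Borane reduces a carboxylic acid (through the acyloxyborane) far faster than methyl esters or an electron-poor trisubstituted alkene, so only the acid carbon, the future C5, becomes CH2OH. C4 is not touched.

Step 5
Reactants: 6 dimethyl (2E,7R)-7-(hydroxymethyl)-3,7-dimethyloct-2-enedioate
Product: 7 dimethyl (2E,7R)-7-formyl-3,7-dimethyloct-2-enedioate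
Conditions: Dess–Martin periodinane (1.3 equiv), CH2Cl2, rt
Reagents that add atoms: none
Why: Hypervalent-iodine oxidation of the primary alcohol under neutral conditions. The aldehyde has no α-hydrogen, so C4 cannot epimerise, and the β-formyl ester is never exposed to base.

Step 6
Reactants: 7 dimethyl (2E,7R)-7-formyl-3,7-dimethyloct-2-enedioate; 8 allyltriphenylphosphonium bromide
Product: 10 dimethyl (2E,7R)-7-[(1E)-buta-1,3-dien-1-yl]-3,7-dimethyloct-2-enedioate, via Z diene 9 (not isolated)
Conditions: 8, KN(SiMe3)2 (1.1 equiv), THF, −78 °C; then 7, −78 to 0 °C; then I2 (5 mol %), CH2Cl2, visible light, rt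
Reagents that add atoms: none
Why: Wittig olefination with the semi-stabilised allylidene ylide forms C5=C6 as an E/Z mixture. Reversible addition of iodine atoms to the conjugated diene then equilibrates the Z isomer 9 to the more stable E diene, the only isomer that reaches the s-cis conformation easily. The isolated, electron-poor enoate should not isomerise under these conditions.

Step 7
Reactants: 10 dimethyl (2E,7R)-7-[(1E)-buta-1,3-dien-1-yl]-3,7-dimethyloct-2-enedioate
Product: 11 dimethyl (1R,4aR,5R,8aS)-1,4a-dimethyl-1,2,3,4,4a,5,6,8a-octahydronaphthalene-1,5-dicarboxylate
Conditions: Me2AlCl (1.2 equiv), CH2Cl2, −20 °C to rt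
Reagents that add atoms: none
Why: Me2AlCl binds the more basic conjugated ester and lowers the LUMO of the C9=C10 alkene, which adds to the s-cis C5–C8 diene in a concerted, asynchronous [4+2] in which the bond from the β-carbon C10 to C5 is the more advanced. The closest known reaction type is the Lewis-acid-promoted intramolecular Diels–Alder reaction of (2E,8E)-undeca-2,8,10-trienoates to trans-fused octalins, including substrates whose 3-methyl group becomes the angular methyl. Ring A closes as the six-membered tether ring (C10, C1–C5) through a chair-like array of the four-carbon tether, and ring B is the cyclohexene formed by the cycloaddition itself (bonds C5–C10 and C8–C9). C9 relative to C10 follows from suprafacial addition to the E alkene, which keeps the ester cis to C20. C5 relative to C10 (trans ring fusion) follows from the endo position of the complexed ester, which places the tether anti to the diene. The absolute sense of all three new centres comes from C4: of the two chair-like endo transition states, the one with the flat C19 ester rather than the C18 methyl in the pseudo-axial position syn to C20 avoids a methyl–methyl 1,3-diaxial contact. The step therefore needs endo over exo selectivity and diene-face selectivity; the first is secured by Lewis-acid complexation at low temperature and the second by the C4 substituents, and only 1.2 equivalents of Me2AlCl are used so that the hindered C19 ester stays largely uncomplexed and small. Any cis-fused or face-mismatched adducts are diastereomers of 11 and would be removed by chromatography at this stage.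

Step 8
Reactants: 11 dimethyl (1R,4aR,5R,8aS)-1,4a-dimethyl-1,2,3,4,4a,5,6,8a-octahydronaphthalene-1,5-dicarboxylate
Product: 12 (1R,4aS,5R,8aR)-5-(methoxycarbonyl)-5,8a-dimethyl-1,2,4a,5,6,7,8,8a-octahydronaphthalene-1-carboxylic acid
Conditions: LiOH (3 equiv), THF/MeOH/H2O (2:1:1), 50 °C; then 1 M HCl
Reagents that add atoms: water O (as aqueous LiOH)
Why: Saponification discriminates on steric grounds: the equatorial ester on C9 is hydrolysed, while the axial ester on quaternary C4 (C19) is inert under these conditions. C9 already holds its substituent equatorial, so enolisation cannot change it.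

Step 9
Reactants: 12 (1R,4aS,5R,8aR)-5-(methoxycarbonyl)-5,8a-dimethyl-1,2,4a,5,6,7,8,8a-octahydronaphthalene-1-carboxylic acid
Product: 14 diazoketone (C9–CO–CHN2; C19 methyl ester; C6=C7), via acid chloride 13 (not isolated)
Conditions: (COCl)2 (1.5 equiv), DMF (cat.), CH2Cl2, 0 °C to rt, evaporate; then CH2N2 (3 equiv), Et2O, 0 °C
Reagents that add atoms: oxalyl chloride ClC(=O)C(Cl)=O (chlorine of 13); diazomethane C=[N+]=[N-]
Why: First half of the Arndt–Eistert homologation: the acid chloride acylates diazomethane and the excess reagent removes HCl. The molecule holds only an isolated alkene and a hindered ester here, so nothing needs protection.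

Step 10
Reactants: 14 diazoketone (C9–CO–CHN2; C19 methyl ester; C6=C7)
Product: 16 morpholine amide ester (C9–CH2–CO–morpholin-4-yl; C19 methyl ester; C6=C7), via ketene 15 (not isolated)
Conditions: AgO2CPh (10 mol %), Et3N (3 equiv), morpholine (2 equiv), THF, rt, dark
Reagents that add atoms: morpholine C1COCCN1
Why: Silver-catalysed Wolff rearrangement: C9 migrates with retention to the carbene carbon (the inserted C11) and ketene 15 is trapped by morpholine. A morpholine amide accepts one equivalent of an organolithium as a Weinreb amide does, but has no N–O bond that the thiolate of step 11 could attack.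

Step 11
Reactants: 16 morpholine amide ester (C9–CH2–CO–morpholin-4-yl; C19 methyl ester; C6=C7)
Product: 17 morpholine amide acid (16 with free C19 carboxylic acid)
Conditions: NaSEt (5 equiv), DMF, 100 °C; then 1 M HCl
Reagents that add atoms: none
Why: SN2 O-demethylation: the thiolate attacks the methyl carbon, so the hindrance at the axial C19 carbonyl does not matter. The tertiary amide and the isolated alkene are inert, and this is the last point at which so forcing a step is harmless.

Step 12
Reactants: 17 morpholine amide acid (16 with free C19 carboxylic acid)
Product: 19 acetal pseudo-ester amide (C7 dimethyl acetal; C19-to-C6 methoxy-γ-lactone; C12 morpholine amide), via lactol aldehyde 18 (not isolated)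
Conditions: O3, CH2Cl2/MeOH (4:1), −78 °C; Me2S (5 equiv), −78 °C to rt; then TsOH·H2O (10 mol %), MeOH, rt
Reagents that add atoms: ozone [O-][O+]=O (oxygen atoms of 18); methanol CO
Why: Ozonolysis with reductive work-up cleaves the only alkene to the C6 and C7 aldehydes. The cis C19 acid captures the C6 aldehyde as a five-membered hydroxy lactone, which acidic methanol turns into the methyl pseudo-ester while the unhindered C7 aldehyde becomes a dimethyl acetal. The two termini are thus told apart by the neighbouring acid, and C19 and C6 are protected in one group.

Step 13
Reactants: 19 acetal pseudo-ester amide (C7 dimethyl acetal; C19-to-C6 methoxy-γ-lactone; C12 morpholine amide); 20 2-methylprop-2-en-1-ol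
Product: 22 keto acetate (C12 ketone carrying CH2–C(=CH2)–CH2OAc; C7 dimethyl acetal; methoxy-γ-lactone), via dilithium hemiaminal alkoxide 21 (not isolated)
Conditions: 20 (1.5 equiv), n-BuLi (3.1 equiv), TMEDA, Et2O, 0 °C to rt; then 19, THF, −78 °C; then Ac2O (4 equiv), −78 to 0 °C; aq. NH4Cl
Reagents that add atoms: acetic anhydride CC(=O)OC(C)=O
Why: The C,O-dilithio derivative of 20 (allylic metalation) adds through carbon to the morpholine amide and stops at the stable tetrahedral adduct 21, which forms C12–C13. At −78 °C the unhindered amide should react well before the lactone carbonyl on quaternary C4. Acetylation of the alkoxide in the same flask puts the leaving group on C15, and work-up releases the ketone with the alkene out of conjugation at C16=C17.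

Step 14
Reactants: 22 keto acetate (C12 ketone carrying CH2–C(=CH2)–CH2OAc; C7 dimethyl acetal; methoxy-γ-lactone)
Product: 23 keto acetate aldehyde (22 with free C7 aldehyde)
Conditions: PPTS (0.2 equiv), acetone/H2O (9:1), 45 °C
Reagents that add atoms: water O
Why: Mild acid hydrolysis of the dialkyl acetal. The acyloxy acetal of the pseudo-ester ionises far less readily because its oxocarbenium ion is destabilised by the acyl group, and the conditions are too mild to move the C16=C17 alkene.

Step 15
Reactants: 23 keto acetate aldehyde (22 with free C7 aldehyde)
Product: 24 enal (23 with the C8=C14 methylene; a 2-substituted acrolein)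
Conditions: 37 % aq. CH2O (1.5 equiv), pyrrolidine (10 mol %), EtCO2H (10 mol %), i-PrOH, 45 °C
Reagents that add atoms: formaldehyde C=O
Why: Amine-catalysed Mannich condensation and elimination (α-methylenation of aldehydes): the enamine forms at the unhindered aldehyde far faster than at the ketone and puts C14 in place. Any material that already closes ring C here is on the pathway of step 16.

Step 16
Reactants: 24 enal (23 with the C8=C14 methylene; a 2-substituted acrolein)
Product: 26 bicyclic pseudo-ester (rings C and D closed; C7 aldehyde; C12 ketone; C16=C17; methoxy-γ-lactone), via Michael adduct 25 (not isolated)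
Conditions: DBU (1.5 equiv), THF, 0 °C to rt; then Pd(PPh3)4 (5 mol %), 50 °C
Reagents that add atoms: none
Why: Intramolecular Michael addition of the doubly activated C13–H (α to the ketone and allylic) to the acrolein closes ring C as a six-membered ring (6-endo-trig, bond C13–C14) and gives 25. Pd(PPh3)4 then ionises the allylic acetate, and the aldehyde enolate attacks the π-allyl terminus C15 (Tsuji–Trost allylation, the same ring closure that completes trimethylenemethane-type [3+2] annulations), which closes ring D and makes C8 quaternary. C13 can epimerise and C15 can reach C8 only from the face on which the C13 arm is axial; allylic strain with the exocyclic enolate holds the bulky C10 group on C9 axial on the other face, so the bridge should form anti to C10 as in the target.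

Step 17
Reactants: 26 bicyclic pseudo-ester (rings C and D closed; C7 aldehyde; C12 ketone; C16=C17; methoxy-γ-lactone)
Product: 27 bicyclic lactol (26 with OH in place of OMe on C6)
Conditions: 1 M HCl/THF (1:3), 40 °C
Reagents that add atoms: water O
Why: Acid hydrolysis of the pseudo-ester to the hydroxy lactone (pseudo-acid). Dilute aqueous acid should not protonate the C16=C17 alkene, whose cation would sit β to the C12 carbonyl, and the aldehyde has no α-hydrogen.

Step 18
Reactants: 27 bicyclic lactol (26 with OH in place of OMe on C6)
Product: 29 7,12-dioxo-6,7-seco-ent-kaur-16-ene-6,19-dioic acid (CNP0320711.1), via cyclic anhydride 28 (not isolated)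
Conditions: Dess–Martin periodinane (1.5 equiv), CH2Cl2, rt; then 1 M LiOH, THF/H2O, 0 °C; 1 M HCl to pH 2
Reagents that add atoms: water O (as aqueous LiOH)
Why: The lactol is a secondary alcohol and is oxidised to the cyclic anhydride, whereas the periodinane cannot oxidise the C7 aldehyde in an anhydrous medium; this is how C6 reaches the acid level without C7 being touched. Hydroxide then opens the anhydride to the cis diacid.

## Compound list

1 | 5-chloropent-1-yne | C#CCCCCl | starting material
2 | methyl (2E)-6-chloro-3-methylhex-2-enoate | COC(=O)/C=C(\C)CCCCl | intermediate
3 | dimethyl 2-methylpropanedioate (dimethyl methylmalonate) | COC(=O)C(C)C(=O)OC | starting material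
4 | dimethyl 2-[(4E)-6-methoxy-4-methyl-6-oxohex-4-en-1-yl]-2-methylpropanedioate | COC(=O)/C=C(\C)CCCC(C)(C(=O)OC)C(=O)OC | intermediate
5 | (2R,6E)-8-methoxy-2-(methoxycarbonyl)-2,6-dimethyl-8-oxooct-6-enoic acid | COC(=O)/C=C(\C)CCC[C@@](C)(C(=O)OC)C(=O)O | intermediate
6 | dimethyl (2E,7R)-7-(hydroxymethyl)-3,7-dimethyloct-2-enedioate | COC(=O)/C=C(\C)CCC[C@@](C)(C(=O)OC)CO | intermediate
7 | dimethyl (2E,7R)-7-formyl-3,7-dimethyloct-2-enedioate | COC(=O)/C=C(\C)CCC[C@@](C)(C(=O)OC)C=O | intermediate
8 | allyltriphenylphosphonium bromide | C=CC[P+](c1ccccc1)(c1ccccc1)c1ccccc1.[Br-] | starting material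
9 | dimethyl (2E,7R)-7-[(1Z)-buta-1,3-dien-1-yl]-3,7-dimethyloct-2-enedioate (Z diene; not isolated) | COC(=O)/C=C(\C)CCC[C@@](C)(C(=O)OC)/C=C\C=C | intermediate
10 | dimethyl (2E,7R)-7-[(1E)-buta-1,3-dien-1-yl]-3,7-dimethyloct-2-enedioate (triene precursor of the key step) | COC(=O)/C=C(\C)CCC[C@@](C)(C(=O)OC)/C=C/C=C | intermediate
11 | dimethyl (1R,4aR,5R,8aS)-1,4a-dimethyl-1,2,3,4,4a,5,6,8a-octahydronaphthalene-1,5-dicarboxylate (trans-octalin; product of the key step) | COC(=O)[C@H]2[C@]1(C)CCC[C@@](C)(C(=O)OC)[C@H]1C=CC2 | intermediate
12 | (1R,4aS,5R,8aR)-5-(methoxycarbonyl)-5,8a-dimethyl-1,2,4a,5,6,7,8,8a-octahydronaphthalene-1-carboxylic acid (acid on C9; C19 methyl ester) | OC(=O)[C@H]2[C@]1(C)CCC[C@@](C)(C(=O)OC)[C@H]1C=CC2 | intermediate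
13 | acid chloride of 12 (C9–COCl; not isolated) | ClC(=O)[C@H]2[C@]1(C)CCC[C@@](C)(C(=O)OC)[C@H]1C=CC2 | intermediate
14 | diazoketone (C9–CO–CHN2; C19 methyl ester; C6=C7; C4, C5, C9, C10 as in 11) | [N-]=[N+]=CC(=O)[C@H]2[C@]1(C)CCC[C@@](C)(C(=O)OC)[C@H]1C=CC2 | intermediate
15 | ketene from 14 (C9–CH=C=O; not isolated) | O=C=C[C@H]2[C@]1(C)CCC[C@@](C)(C(=O)OC)[C@H]1C=CC2 | intermediate
16 | morpholine amide ester (C9–CH2–CO–morpholin-4-yl; C19 methyl ester; C6=C7; ring centres as in 11) | O=C(C[C@H]2[C@]1(C)CCC[C@@](C)(C(=O)OC)[C@H]1C=CC2)N1CCOCC1 | intermediate
17 | morpholine amide acid (16 with free C19 carboxylic acid) | O=C(C[C@H]2[C@]1(C)CCC[C@@](C)(C(=O)O)[C@H]1C=CC2)N1CCOCC1 | intermediate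
18 | lactol aldehyde (C6=C7 cleaved; C7 aldehyde; C6 as hydroxy-γ-lactone with C19; not isolated) | O=C(C[C@H](CC=O)[C@]1(C)CCC[C@@]2(C)C(=O)OC(O)[C@@H]12)N1CCOCC1 | intermediate
19 | acetal pseudo-ester amide (C7 dimethyl acetal; C19-to-C6 methoxy-γ-lactone cis-fused to ring A; C12 morpholine amide) | O=C(C[C@H](CC(OC)OC)[C@]1(C)CCC[C@@]2(C)C(=O)OC(OC)[C@@H]12)N1CCOCC1 | intermediate
20 | 2-methylprop-2-en-1-ol | C=C(C)CO | starting material
21 | dilithium hemiaminal alkoxide from 19 and dilithiated 20 (not isolated) | [Li+].[Li+].[O-]CC(=C)CC([O-])(N1CCOCC1)C[C@H](CC(OC)OC)[C@]1(C)CCC[C@@]2(C)C(=O)OC(OC)[C@@H]12 | intermediate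
22 | keto acetate (C12 ketone carrying CH2–C(=CH2)–CH2OAc = C13, C16, C17, C15; C7 dimethyl acetal; methoxy-γ-lactone) | CC(=O)OCC(=C)CC(=O)C[C@H](CC(OC)OC)[C@]1(C)CCC[C@@]2(C)C(=O)OC(OC)[C@@H]12 | intermediate
23 | keto acetate aldehyde (22 with free C7 aldehyde) | CC(=O)OCC(=C)CC(=O)C[C@H](CC=O)[C@]1(C)CCC[C@@]2(C)C(=O)OC(OC)[C@@H]12 | intermediate
24 | enal (23 with the C8=C14 methylene) | CC(=O)OCC(=C)CC(=O)C[C@H](C(=C)C=O)[C@]1(C)CCC[C@@]2(C)C(=O)OC(OC)[C@@H]12 | intermediate
25 | Michael adduct (ring C closed by C13–C14; CHO on C8; 1-(acetoxymethyl)vinyl on C13; epimers at C8 and C13; not isolated) | CC(=O)OCC(=C)C1CC(C=O)[C@@H](CC1=O)[C@]1(C)CCC[C@@]2(C)C(=O)OC(OC)[C@@H]12 | intermediate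
26 | bicyclic pseudo-ester (rings C and D closed; C7 aldehyde; C12 ketone; C16=C17; methoxy-γ-lactone) | C=C1C[C@]2(C=O)C[C@H]1C(=O)C[C@H]2[C@]1(C)CCC[C@@]2(C)C(=O)OC(OC)[C@@H]12 | intermediate
27 | bicyclic lactol (26 with OH in place of OMe on C6) | C=C1C[C@]2(C=O)C[C@H]1C(=O)C[C@H]2[C@]1(C)CCC[C@@]2(C)C(=O)OC(O)[C@@H]12 | intermediate
28 | cyclic C6/C19 anhydride of the target (not isolated) | C=C1C[C@]2(C=O)C[C@H]1C(=O)C[C@H]2[C@]1(C)CCC[C@@]2(C)C(=O)OC(=O)[C@@H]12 | intermediate
29 | 7,12-dioxo-6,7-seco-ent-kaur-16-ene-6,19-dioic acid (CNP0320711.1) | C=C1C[C@]2(C=O)C[C@H]1C(=O)C[C@H]2[C@]1(C)CCC[C@@](C)(C(=O)O)[C@H]1C(=O)O | target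

## Step count and least certain steps

Total: 18 steps. Longest linear sequence: 18 steps (1 to 29); compounds 3, 8 and 20 enter as single building blocks.

**Step 7 (key step).** The most likely failure is low reactivity of the β,β-disubstituted enoate toward an unactivated diene. Warming would then be needed, and that would let Lewis-acid-induced diene oligomerisation compete and would erode both the endo preference and the face selectivity that rests on a modest steric difference at C4. The fallback sets out from 10 and returns at 12, and activates the dienophile as an aldehyde instead of an ester. i-Bu2AlH (CH2Cl2, −78 °C) should reduce the unhindered conjugated ester before the ester on quaternary C4 and give the allylic alcohol F1. MnO2 would give the trienal F2. One equivalent of Me2AlCl at −78 °C would bind only the far more basic aldehyde and bring about the cycloaddition of this much stronger dienophile to the octalin aldehyde F3. NaClO2 (NaH2PO4, 2-methylbut-2-ene) would then give acid 12 directly.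

**Step 16.** The most likely failure is loss of site control in the palladium stage: allylation at the ketone α′-carbon C11 (an isomeric bridged ketone) or at oxygen. Base-induced migration of C16=C17 into conjugation before ring D closes is a second risk, and the face selectivity at C8 rests on a conformational argument. The fallback sets out from 24 and returns at 26 by way of isolated 25, and changes how the nucleophile is generated. The Michael stage is run alone (0.1 equiv DBU) and 25 is isolated. Ring D is then closed by dual catalysis with benzhydrylamine and Pd(PPh3)4 in the presence of a weak acid: only the aldehyde is converted into an enamine, which attacks the π-allylpalladium complex (amine/palladium α-allylation of α-branched aldehydes). This fallback makes no compound outside the list (F0).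

**Step 13.** The most likely failure is attack of the allylic organolithium on the lactone carbonyl of the pseudo-ester, or deprotonation at C11 in place of addition. The fallback sets out from 19 and returns at 22, and replaces the organolithium by reagents that do not touch lactones. Cp2Zr(H)Cl (THF, rt) reduces the tertiary amide to the aldehyde F4. Indium metal with 2-(bromomethyl)allyl acetate in THF/H2O (Barbier allylation) gives the homoallylic alcohol F5. Dess–Martin oxidation then gives 22.

**Step 3.** The most likely failure is insufficient discrimination between the enantiotopic esters (or the opposite sense) with this particular chain, together with slow hydrolysis of the enoate ester. The fallback sets out from 4 and returns at 5 by classical resolution. KOH (1.0 equiv, MeOH, 0 °C to rt) gives the racemic half-ester F6. Fractional crystallisation of its salt with 1-phenylethanamine gives the salt F7 (the amine would be used as the enantiomer whose salt with (R)-5 is the less soluble one), and acidification returns 5.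

## Further compounds

F1 | step 7 | methyl (2R,6E)-2-[(1E)-buta-1,3-dien-1-yl]-8-hydroxy-2,6-dimethyloct-6-enoate | OC/C=C(\C)CCC[C@@](C)(C(=O)OC)/C=C/C=C
F2 | step 7 | methyl (2R,6E)-2-[(1E)-buta-1,3-dien-1-yl]-2,6-dimethyl-8-oxooct-6-enoate | O=C/C=C(\C)CCC[C@@](C)(C(=O)OC)/C=C/C=C
F3 | step 7 | octalin aldehyde (11 with CHO in place of the ester on C9) | O=C[C@H]2[C@]1(C)CCC[C@@](C)(C(=O)OC)[C@H]1C=CC2
F0 | step 16 | none | none
F4 | step 13 | C12 aldehyde (19 with CHO in place of the morpholine amide) | O=CC[C@H](CC(OC)OC)[C@]1(C)CCC[C@@]2(C)C(=O)OC(OC)[C@@H]12
F5 | step 13 | homoallylic alcohol (22 with CH(OH) at C12; carbinol epimers) | CC(=O)OCC(=C)CC(O)C[C@H](CC(OC)OC)[C@]1(C)CCC[C@@]2(C)C(=O)OC(OC)[C@@H]12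
F6 | step 3 | racemic 8-methoxy-2-(methoxycarbonyl)-2,6-dimethyl-8-oxooct-6-enoic acid (6E) | COC(=O)/C=C(\C)CCCC(C)(C(=O)OC)C(=O)O
F7 | step 3 | 1-phenylethanaminium salt of 5 (hand of the amine not drawn) | COC(=O)/C=C(\C)CCC[C@@](C)(C(=O)OC)C(=O)[O-].CC([NH3+])c1ccccc1
A1 | alternative 1 | methyl 4-oxo-1-[2-oxo-3-(trimethylsilyl)propyl]cyclohexa-2,5-diene-1-carboxylate | COC(=O)C1(CC(=O)C[Si](C)(C)C)C=CC(=O)C=C1
A2 | alternative 1 | methyl 6-hydroxy-4-oxo-6-[(trimethylsilyl)methyl]bicyclo[3.2.1]oct-2-ene-1-carboxylate (β-hydroxysilane) | O[C@@]1(C[Si](C)(C)C)C[C@]2(C(=O)OC)C[C@H]1C(=O)C=C2
A3 | alternative 2 | citraconate ester of the C7 carbinol of the C16-ketal bicycle carrying an (E)-penta-2,4-dien-2-yl group on C9 | O1CCOC13C[C@]2(COC(=O)/C=C(/C)C(=O)OC)C[C@H]3C(=O)C[C@H]2/C(C)=C/C=C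
A4 | alternative 2 | lactone-bridged cycloadduct | O1CCOC13C[C@]2(CO4)C[C@H]3C(=O)C[C@H]2[C@]5(C)C=CC[C@@](C)(C(=O)OC)[C@H]5C4=O
A5 | alternative 3 | C12 acid chloride with a 3-[(trimethylsilyl)methyl]cyclopent-3-ene ring D on C8 (C7 ethyl thioester; C6 and C19 methyl esters) | C[Si](C)(C)CC1=CC[C@](C1)(C(=O)SCC)[C@@H](CC(Cl)=O)[C@]1(C)CCC[C@@](C)(C(=O)OC)[C@H]1C(=O)OC
A6 | alternative 3 | bicyclic methylene ketone thioester | C=C1C[C@]2(C(=O)SCC)C[C@H]1C(=O)C[C@H]2[C@]1(C)CCC[C@@](C)(C(=O)OC)[C@H]1C(=O)OC
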